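# Proposed total synthesis of CNP0174688.1 by way of a 3‑arylindanone ring expansion

Numbering convention: flavan numbering is used for both units (O1, C2, C3, C4, C4a, C5–C8, C8a; ring B primed). Unit M is the flavan‑3‑ol, unit T the flavan‑3,4‑diol. Compound numbers 1–35 are those of the steps and the compound list.

## Analysis of the target

The target is a 4→6 linked biflavanoid: unit M is a 2‑(3,4‑dihydroxyphenyl)‑7,8‑dihydroxyflavan‑3‑ol and unit T a 2‑(4‑hydroxyphenyl)‑7,8‑dihydroxyflavan‑3,4‑diol of the teracacidin type, joined from C4 of unit M to C6 of ring A of unit T. Unit M has the triad 2R,3R,4S, that is 2,3‑cis and 3,4‑trans, so the aryl groups at C2 and C4 lie on opposite faces of ring C and the C3 hydroxyl shares the face of the C2 aryl. Unit T has 2R,3R,4R with the aryl group and both hydroxyls on one face, an all‑cis array in which both oxygens sit on the hindered side. The two triads are separated by an aromatic ring, so neither can direct the other and each needs its own source of absolute configuration. Sensitive points are the benzylic C4 hydroxyl of unit T (ionisable, because O1 is ortho and O7 para to C4a), the oxidisable catechol and pyrogallol‑type rings, and the C4(M)–C6(T) diarylmethine bond, which acid can cleave once the oxygen para to C6 is electron‑releasing. The difficulty is therefore stereochemical (six centres, two contra‑steric relationships) and protective (seven phenols that can only be freed at the very end). The strategy rests on ring C of unit M: O1 lies between C8a and C2, and if it is deleted C8a is bonded to C2, giving the five‑membered ketone of a 3‑arylindan‑1‑one whose C3 is C4 of unit M and whose aryl group is ring A of unit T.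

## Retrosynthetic reasoning

**35 ⇒ 34.** Seven O–benzyl bonds are cut. Hydrogenolysis is the only deprotection mild enough for a free flavan‑3,4‑diol, so every phenol must be a benzyl ether at the end and every other protecting group must be gone before it.

**34 ⇒ 33 ⇒ 32.** The C3–O bond of unit T is cut with inversion, back to a C3 bromide. Both oxygens of the all‑cis triad lie on the face of the C2 aryl, which no external reagent approaches. An oxygen tethered to O4 (the carbonate of 33) can only enter cis to O4, so the forward step has to carboxylate the C4 alkoxide of 32 and let it displace bromide. The same reduction that opens the carbonate also removes the pivalate of unit M.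

**32 ⇒ 31 ⇒ 29.** The C4–H and C3–Br bonds of unit T are cut. Bromine enters the enol derivative anti to the C2 aryl, and hydride then adds to the ketone to give the equatorial alcohol, cis to the aryl and trans to bromine. Both are substrate‑controlled from C2 alone, so the whole triad follows from one centre.

**29 ⇒ 27 + 28.** The C2–C1′ bond of unit T is cut. This is the one bond whose formation can carry the absolute configuration of unit T under catalyst control. Hydrogenation of a flavonol would also reach the all‑cis array, but in both senses, because unit M is too far away to bias the face. The forward reaction is an enantioselective conjugate arylation of chromone 27 by boronic acid 28.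

**27 ⇒ 24 ⇒ 23 ⇒ 22.** The pyranone ring is taken apart at O1–C2, C3–C4 and C4–C4a. Phenol 22 has one free ortho position, so a magnesium‑mediated formylation, an acetylide addition and an oxidation–cyclisation build the chromone. No strong acid is needed, which matters because 22 carries a free oxygen para to the diarylmethine carbon.

**22 ⇒ 21.** The S–O bond of the sulfonate is cut. The sulfonate marks the future O1 of unit T from the first step. It cannot migrate to the neighbouring oxygens, it withstands acid, peracid, amide bases and Grignard reagents, and it deactivates ring A of unit T towards peracid and towards ipso protonation.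

**21 ⇒ 19 ⇒ 16 + 17 ⇒ 15.** Ring C of unit M is opened at C2: first the C2–H bond (hydride addition to the oxocarbenium ion that arises from ketone 19 through hemiketal 20), then the C2–aryl bond (Grignard reagent 18 from bromide 17), then the lactone as amide 16. The amide is interposed because an aryl ester would take up two equivalents of the aryl nucleophile. The C3 ester is a pivalate, the one acyl group that survives the Grignard step and can still shield or bridge the face of C2 on which it sits.

**15 ⇒ 14 ⇒ 13.** The C3–O bond of unit M is cut. The lactone enolate of 13 is hydroxylated anti to the C4 aryl, which gives the 3,4‑trans relationship of the target.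

**13 ⇒ 11 (through 12).** This is the key disconnection: O1–C8a and O1–C2 are cut and C8a is joined to C2, which contracts the lactone to indanone 11. Nowhere else in unit M can one oxygen be removed to leave a carbocycle that is easy to make in enantioenriched form. The gain is that C4 is set on a rigid five‑membered ring, and that the lactone delivers C2 as a carbonyl and C3 as an enolisable methylene. The forward reaction must migrate the aryl carbon and not the methylene.

**11 ⇒ 10 ⇒ 8.** The C3–H bond of the indanone is cut. Racemic 8 is dehydrogenated through 9 to indenone 10, and a copper hydride with a chiral bisphosphine returns the hydrogen to one face.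

**8 ⇒ 7 ⇒ 6 ⇒ 5.** The C3–C3a bond is cut (Nazarov cyclisation of chalcone 5). The cyclisation needs hot acid, which benzyl ethers would not survive, so it is run on methyl ethers. These are exchanged for benzyl ethers (6 to 7 to 8) while the material is still racemic and robust.

**5 ⇒ 3 + 4; 3 ⇒ 2 ⇒ 1.** The enone double bond is cut by aldol condensation between aldehyde 3 and ketone 4. Aldehyde 3 comes from 1 by sulfonylation of its most acidic hydroxyl and methylation of the other two.

## Alternatives that were turned down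

**Alternative 1:** The disconnection removes the C3–C4 and C4–C4a bonds of unit M together, so that C4 is assembled from an aryl aldehyde carrying ring A of unit T, a metallated arylacetylene and the ring A phenol of unit M. In the forward sense the acetylide adds to the aldehyde and a chiral phosphoric acid ionises the propargylic carbinol through its para oxygen to a quinone methide, which the phenol attacks through its ortho carbon to give A1 with C4 set.

- For it: three fragments combine in one flask, C4 is created together with both of its aryl bonds, and the para oxygen that later becomes O1 of unit T also serves as the activating group. In convergence and in step count up to C4 it is stronger than the indanone route, which spends a cyclisation, a dehydrogenation and a reduction on the same carbon.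
- Against it: the nucleophile is a catechol‑type phenol with an open para position, so ortho‑C, para‑C and O attack are not distinguished by structure. The cation is delocalised into the alkyne, so allene formation competes. Enantioselection must come from an ion pair with a quinone methide flanked by two benzyloxy groups.
- After A1 the alkyne still has to become the 2,3‑cis oxygenated C2–C3 unit, next to a very ionisable diarylmethine.
- Comparison: the chosen strategy gives up convergence and gains a lactone in which C2 is already a carbonyl and C3 already enolisable, with C4 set by a conjugate reduction whose sense is fixed by one ligand.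

**Alternative 2:** Both pyran rings are cut at O1–C8a, which leads back to an open chain in which each benzylic C2 carries a free hydroxyl and each ring A an ortho bromide. The forward key step is a twofold palladium‑catalysed aryl ether formation (Pd(OAc)2, a bulky binaphthyl dialkylphosphine, Cs2CO3) that closes both rings in one operation and gives A2.

- For it: the bond formed is aryl–oxygen, so both C2 centres keep the configuration they had in the open chain, no cation is involved, and the endgame is shorter than here, where the two rings are closed by separate sequences. On fidelity at C2 it is at least as strong.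
- Against it: all six stereocentres and five differentiated oxygens must be in place on a flexible chain before the step, which moves the whole stereochemical problem into acyclic chemistry. Both bromides are flanked by a benzyloxy group and an alkyl branch, the least favourable case for oxidative addition and C–O reductive elimination. Secondary benzylic alkoxides on palladium are prone to β‑hydride elimination to aryl ketones.
- Comparison: the chosen route uses ring templates, each new centre being set on a six‑membered ring next to an existing one. Its one aryl–oxygen bond is made by a 1,2‑shift that is necessarily intramolecular.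

**Alternative 3:** Only ring C of unit T is cut, at O1–C2, back to a C8a phenol facing a cis‑oxirane across C2 and C3 with the C4 carbinol already present. Under pyridinium p‑toluenesulfonate at low temperature the phenol would open the oxirane at benzylic C2 with inversion and give A3, the all‑cis triad appearing in one step.

- For it: the three centres of unit T come from one stereospecific event, no oxidation‑state changes follow, and it is two to three steps shorter than the bromination, reduction and carbonate sequence used here for the same triad.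
- Against it: C2 carries a para‑benzyloxyphenyl group, so the oxirane can ionise before the phenol arrives, and the trans isomer then forms. Attack at C3 to give a five‑membered ring is the competing mode. The Z‑olefin and its face‑selective epoxidation next to the C4 carbinol must be controlled beforehand. Acid is applied to a molecule that already contains the ionisable C4 oxygen.
- Comparison: the chosen plan fixes C2 of unit T by forming its carbon–carbon bond under catalyst control, where ionisation cannot erode it. The two oxygens are then placed by a hydride addition and an internal displacement that each have a single stereochemical outcome.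

Key step: step 9

Remark on the chemistry: the antipodes of the chiral ligands in steps 8 and 19 are assigned by analogy with simpler β‑aryl cyclopentenones and chromones; if a model substrate shows the opposite sense, the mirror‑image ligand is used without other change. The spatial arrangement at C4 of unit M is the same from 11 to 35; its CIP label alternates (R in 11, 16 and 19; S in 13–15 and 20–22; R in 23–34; S in 35) only because the priorities of the two aryl branches change.

## Steps

Step 1
Reactants: 1 2,3,4-trihydroxybenzaldehyde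
Product: 2 4-formyl-2,3-dihydroxyphenyl 4-methylbenzenesulfonate
Conditions: TsCl (1.0 equiv), Et3N (1.1 equiv), CH2Cl2, −20 → 0 °C
Reagents that add atoms: 4-methylbenzenesulfonyl chloride, Cc1ccc(cc1)S(Cl)(=O)=O
Why: Sulfonylation of the most acidic phenol; O4 is para to the formyl group, O2 is hydrogen‑bonded to it and O3 is flanked on both sides, so one equivalent of sulfonyl chloride should mark O4, the future O1 of unit T. A sulfonate is chosen because transfer to a neighbouring phenoxide would need an endocyclic displacement at sulfur.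

Step 2
Reactants: 2 4-formyl-2,3-dihydroxyphenyl 4-methylbenzenesulfonate
Product: 3 4-formyl-2,3-dimethoxyphenyl 4-methylbenzenesulfonate
Conditions: MeI, K2CO3, DMF, rt
Reagents that add atoms: iodomethane, CI
Why: Williamson etherification of the two remaining phenols; methyl ethers are used because they and the sulfonate survive the hot acid of step 4.

Step 3
Reactants: 3 4-formyl-2,3-dimethoxyphenyl 4-methylbenzenesulfonate; 4 1-(2,3-dimethoxyphenyl)ethan-1-one
Product: 5 (E)-4-[3-(2,3-dimethoxyphenyl)-3-oxoprop-1-en-1-yl]-2,3-dimethoxyphenyl 4-methylbenzenesulfonate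
Conditions: HCl (4 M in dioxane, cat.), EtOH, rt → 50 °C
Reagents that add atoms: none
Why: Acid‑catalysed Claisen–Schmidt condensation; acid is used instead of hydroxide so that the aryl sulfonate para to the new enone is not hydrolysed, and the E olefin forms under thermodynamic control.

Step 4
Reactants: 5 (E)-chalcone
Product: 6 racemic 3-[2,3-dimethoxy-4-(tosyloxy)phenyl]-6,7-dimethoxyindan-1-one
Conditions: CF3CO2H, 80 °C (sealed)
Reagents that add atoms: none
Why: Nazarov cyclisation of the O‑protonated aryl vinyl ketone; the ring closes at the only free ortho position of the acyl ring, which is para to its 3‑methoxy group, and this fixes the 6,7‑dioxygenation. The new centre is formed racemic and is erased in step 7.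

Step 5
Reactants: 6 racemic tetramethyl ether
Product: 7 racemic 3-[2,3-dihydroxy-4-(tosyloxy)phenyl]-6,7-dihydroxyindan-1-one
Conditions: BBr3, CH2Cl2, −78 → 0 °C; then H2O
Reagents that add atoms: none
Why: Lewis‑acid cleavage of the four aryl methyl ethers; the aryl sulfonate and the ketone are inert to BBr3.

Step 6
Reactants: 7 racemic tetraphenol
Product: 8 racemic 3-[2,3-bis(benzyloxy)-4-(tosyloxy)phenyl]-6,7-bis(benzyloxy)indan-1-one
Conditions: BnBr, K2CO3, DMF, 50 °C, under N2
Reagents that add atoms: benzyl bromide, BrCc1ccccc1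
Why: Williamson benzylation installs the only phenol protection that can be removed at the end without acid or base; the sulfonate stays on its oxygen for the reason stated in step 1.

Step 7
Reactants: 8 racemic tetrabenzyl indanone
Product: 10 3-[2,3-bis(benzyloxy)-4-(tosyloxy)phenyl]-6,7-bis(benzyloxy)-1H-inden-1-one, via silyl enol ether 9 (not isolated)
Conditions: LiHMDS, TMSCl, THF, −78 °C; then Pd(OAc)2 (10 mol %), O2 (1 atm), DMSO, rt
Reagents that add atoms: none
Why: Saegusa–Ito oxidation of the C1–C2 enol silane; it is mild towards benzyl ethers and removes the racemic centre so that it can be re‑set with control.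

Step 8
Reactants: 10 3-arylindenone
Product: 11 (3R)-3-[2,3-bis(benzyloxy)-4-(tosyloxy)phenyl]-6,7-bis(benzyloxy)indan-1-one
Conditions: Cu(OAc)2·H2O (5 mol %), (S)-DTBM-SEGPHOS (5.5 mol %), (EtO)2MeSiH, t-BuOH, toluene, 0 °C; then aq NH4F
Reagents that add atoms: none
Why: Copper hydride catalysed asymmetric conjugate reduction of a β‑aryl cyclopentenone; the ligand‑bound CuH delivers hydride to one face of C3 and tert‑butanol protonates the enolate, so the C3 centre (C4 of unit M) is set by the catalyst.

Step 9
Reactants: 11 (3R)-3-arylindan-1-one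
Product: 13 (4S)-4-[2,3-bis(benzyloxy)-4-(tosyloxy)phenyl]-7,8-bis(benzyloxy)-3,4-dihydrocoumarin, via Criegee adduct 12 (not isolated)
Conditions: mCPBA (2 equiv), NaHCO3, CH2Cl2, 0 °C → rt
Reagents that add atoms: 3-chloroperoxybenzoic acid, OOC(=O)c1cccc(Cl)c1
Why: Baeyer–Villiger oxidation: the peracid adds to the C1 carbonyl of 11 to give adduct 12, and the aryl carbon C7a then shifts from carbon to oxygen as 3‑chlorobenzoate leaves. The closest known reaction type is the peracid oxidation of 1‑indanones and of ortho‑alkoxyaryl ketones to aryl esters. Ring C of unit M is closed by ring expansion and not by cyclisation of a chain: oxygen is inserted into the C7a–C1 bond of the five‑membered ketone, which makes O1–C8a and O1–C2 and leaves the six‑membered lactone. No stereocentre is formed; the carbon set in step 8 is not touched, and its label changes from R to S by priority alone. The step needs migration of the aryl carbon and not of the C2 methylene; the benzyloxy group ortho to C7a raises its migratory aptitude, and the C1–C7a bond can lie antiperiplanar to the O–O bond in 12. It also needs the peracid to spare the other oxygenated rings; the sulfonate lowers the electron density of ring A of unit T, hydrogencarbonate buffers the acid formed, and the lactone product is less electron‑rich than the ketone.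

Step 10
Reactants: 13 (4S)-lactone
Product: 14 (3R,4S)-4-[2,3-bis(benzyloxy)-4-(tosyloxy)phenyl]-7,8-bis(benzyloxy)-3-hydroxy-3,4-dihydrocoumarin
Conditions: NaHMDS, THF, −78 °C; 2-(phenylsulfonyl)-3-phenyloxaziridine, −78 °C; AcOH quench
Reagents that add atoms: 2-(phenylsulfonyl)-3-phenyloxaziridine, O=S(=O)(N1OC1c1ccccc1)c1ccccc1
Why: Enolate hydroxylation with an N‑sulfonyloxaziridine; the oxidant approaches C3 anti to the C4 aryl group, which gives the 3,4‑trans relationship of unit M. The temperature is kept low so that the aryl ester enolate does not eliminate phenoxide.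

Step 11
Reactants: 14 (3R,4S)-3-hydroxy lactone
Product: 15 (3R,4S)-4-[2,3-bis(benzyloxy)-4-(tosyloxy)phenyl]-7,8-bis(benzyloxy)-2-oxochroman-3-yl pivalate
Conditions: PivCl, pyridine, DMAP (cat.), CH2Cl2, 0 °C → rt
Reagents that add atoms: pivaloyl chloride, CC(C)(C)C(Cl)=O
Why: Acylation under non‑enolising conditions; a pivalate is chosen because it resists the Grignard reagent of step 13 and can still shield or bridge C2 in step 14.

Step 12
Reactants: 15 (3R,4S)-pivaloyloxy lactone
Product: 16 (2R,3R)-3-[3,4-bis(benzyloxy)-2-hydroxyphenyl]-3-[2,3-bis(benzyloxy)-4-(tosyloxy)phenyl]-1-[methoxy(methyl)amino]-1-oxopropan-2-yl pivalate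
Conditions: MeNH(OMe)·HCl, i-PrMgCl, THF, −20 °C
Reagents that add atoms: N,O-dimethylhydroxylamine hydrochloride, CNOC.Cl
Why: Aminolysis of the strained aryl ester by the magnesium amide, far faster than attack on the hindered pivalate; the N‑methoxy‑N‑methylamide prevents the double addition that the lactone would suffer with an aryl nucleophile.

Step 13
Reactants: 16 (2R,3R)-N-methoxy-N-methylamide; 17 4-bromo-1,2-bis(benzyloxy)benzene
Product: 19 (2R,3R)-1-[3,4-bis(benzyloxy)phenyl]-3-[3,4-bis(benzyloxy)-2-hydroxyphenyl]-3-[2,3-bis(benzyloxy)-4-(tosyloxy)phenyl]-1-oxopropan-2-yl pivalate, via aryl Grignard reagent 18 (not isolated)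
Conditions: 17, Mg, THF, rt; then 16 (18 in 3 equiv), THF, −20 → 0 °C; aq NH4Cl at 0 °C
Reagents that add atoms: none
Why: Grignard acylation through the chelated tetrahedral intermediate, which collapses to the ketone only on work‑up; one equivalent of 18 is consumed by the phenol, and aryl Grignard reagents leave the aryl sulfonate alone.

Step 14
Reactants: 19 (2R,3R)-hydroxy ketone
Product: 21 (2R,3R,4S)-7,8-bis(benzyloxy)-2-[3,4-bis(benzyloxy)phenyl]-4-[2,3-bis(benzyloxy)-4-(tosyloxy)phenyl]chroman-3-yl pivalate, via cyclic hemiketal 20 (not isolated)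
Conditions: Et3SiH, BF3·OEt2, CH2Cl2/MeCN, −40 → −10 °C
Reagents that add atoms: none
Why: Reductive etherification: the phenol closes onto the ketone, BF3 ionises hemiketal 20 to the 2‑aryl oxocarbenium ion and the silane reduces it. Allylic strain with the C2 aryl holds the C3 pivalate pseudo‑axial, where it shields or bridges its own face, so hydride should enter anti to O3 along the axial trajectory and give the 2,3‑cis ring with the C4 aryl trans. The sulfonate keeps ring A of unit T from ipso protonation.

Step 15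
Reactants: 21 (2R,3R,4S)-flavan sulfonate
Product: 22 (2R,3R,4S)-7,8-bis(benzyloxy)-2-[3,4-bis(benzyloxy)phenyl]-4-[2,3-bis(benzyloxy)-4-hydroxyphenyl]chroman-3-yl pivalate
Conditions: Mg turnings, MeOH/THF, rt; aq NH4Cl
Reagents that add atoms: none
Why: Reductive S–O cleavage of the aryl sulfonate by electron transfer from magnesium; benzyl ethers and the hindered pivalate are not affected.

Step 16
Reactants: 22 phenol
Product: 23 (2R,3R,4R)-7,8-bis(benzyloxy)-2-[3,4-bis(benzyloxy)phenyl]-4-[2,3-bis(benzyloxy)-5-formyl-4-hydroxyphenyl]chroman-3-yl pivalate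
Conditions: MgCl2, Et3N, (CH2O)n, MeCN, 80 °C; aq citric acid
Reagents that add atoms: paraformaldehyde (as formaldehyde), C=O
Why: Magnesium‑mediated ortho‑formylation of a phenol; the magnesium phenoxide directs formaldehyde to the only free ortho carbon, the future C4a of unit T, and a second formaldehyde oxidises the benzylic alkoxide, all without strong acid.

Step 17
Reactants: 23 salicylaldehyde
Product: 24 (2R,3R,4R)-7,8-bis(benzyloxy)-2-[3,4-bis(benzyloxy)phenyl]-4-[2,3-bis(benzyloxy)-4-hydroxy-5-(1-hydroxyprop-2-yn-1-yl)phenyl]chroman-3-yl pivalate (both carbinol epimers)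
Conditions: HC≡CMgBr (3.5 equiv), THF, −20 → 0 °C; aq NH4Cl
Reagents that add atoms: ethynylmagnesium bromide, C#C[Mg]Br
Why: Grignard addition to the aldehyde after deprotonation of the phenol; the carbinol centre is left uncontrolled because it is oxidised in the next step.

Step 18
Reactants: 24 propargylic alcohol
Product: 27 (2R,3R,4R)-7,8-bis(benzyloxy)-4-[7,8-bis(benzyloxy)-4-oxo-4H-chromen-6-yl]-2-[3,4-bis(benzyloxy)phenyl]chroman-3-yl pivalate, via ynone 25 (not isolated), via enaminone 26 (not isolated)
Conditions: MnO2, CH2Cl2, rt; filter; Et2NH, EtOH, rt → 50 °C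
Reagents that add atoms: none
Why: MnO2 oxidises only the benzylic, propargylic alcohol; diethylamine adds to the terminal ynone, and the phenol then displaces the amine from the enaminone in a 6‑endo addition–elimination, which gives the chromone and not the five‑membered isomer.

Step 19
Reactants: 27 chromone; 28 4-(benzyloxy)phenylboronic acid
Product: 29 (2R,3R,4R)-7,8-bis(benzyloxy)-4-{(2S)-7,8-bis(benzyloxy)-2-[4-(benzyloxy)phenyl]-4-oxochroman-6-yl}-2-[3,4-bis(benzyloxy)phenyl]chroman-3-yl pivalate
Conditions: Pd(OCOCF3)2 (10 mol %), (R)-t-BuPyOx (12 mol %), NH4PF6 (30 mol %), H2O, ClCH2CH2Cl, 60 °C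
Reagents that add atoms: none
Why: Palladium‑catalysed asymmetric conjugate addition of an arylboronic acid to a chromone; the pyridine–oxazoline ligand selects the face of C2 at which the aryl–palladium species inserts, so C2 of unit T is set by the catalyst, unit M being too remote to interfere. The near‑neutral medium avoids ring opening of the flavanone.

Step 20
Reactants: 29 (2S)-flavanone
Product: 31 (2R,3R,4R)-7,8-bis(benzyloxy)-4-{(2R,3R)-7,8-bis(benzyloxy)-2-[4-(benzyloxy)phenyl]-3-bromo-4-oxochroman-6-yl}-2-[3,4-bis(benzyloxy)phenyl]chroman-3-yl pivalate, via silyl enol ether 30 (not isolated)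
Conditions: LiHMDS, TMSCl (in situ), THF, −78 °C; then NBS, THF, −78 → −20 °C
Reagents that add atoms: N-bromosuccinimide, O=C1CCC(=O)N1Br
Why: α‑Bromination of a ketone through its enol silane; bromine adds to C3 anti to the C2 aryl group and gives the trans bromo ketone, and internal trapping of the enolate at −78 °C prevents retro‑oxa‑Michael opening.

Step 21
Reactants: 31 trans-3-bromoflavanone
Product: 32 (2R,3R,4R)-7,8-bis(benzyloxy)-4-{(2R,3S,4R)-7,8-bis(benzyloxy)-2-[4-(benzyloxy)phenyl]-3-bromo-4-hydroxychroman-6-yl}-2-[3,4-bis(benzyloxy)phenyl]chroman-3-yl pivalate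
Conditions: NaBH4, MeOH/THF, −20 °C
Reagents that add atoms: none
Why: Borohydride reduction of the ketone in its diequatorial conformer by axial attack; the new hydroxyl is equatorial, cis to the C2 aryl and trans to bromine, which is the arrangement needed for step 22.

Step 22
Reactants: 32 trans,trans-bromohydrin
Product: 33 cyclic 3,4-carbonate of unit T (all-cis; 2R,3S,4R in flavan numbering) of the hepta-O-benzyl ether carrying the unit M pivalate
Conditions: CO2 (1 atm), Cs2CO3, DMF, 40 °C
Reagents that add atoms: carbon dioxide, O=C=O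
Why: Carboxylation of the C4 alkoxide and intramolecular SN2 displacement of the C3 bromide by the carbonate oxygen (conversion of a vicinal halohydrin into a cyclic carbonate); inversion at C3 places O3 cis to O4 and to the C2 aryl, and neither neighbouring hydrogen is anti to bromine, so elimination cannot compete.

Step 23
Reactants: 33 cyclic carbonate pivalate
Product: 34 (2R,3R,4R)-7,8-bis(benzyloxy)-2-[4-(benzyloxy)phenyl]-6-{(2R,3R,4R)-7,8-bis(benzyloxy)-2-[3,4-bis(benzyloxy)phenyl]-3-hydroxychroman-4-yl}chromane-3,4-diol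
Conditions: LiAlH4, THF, 0 °C → rt; aq potassium sodium tartrate
Reagents that add atoms: none
Why: Hydride reduction cleaves the cyclic carbonate and the hindered pivalate in one operation without touching benzyl ethers or any stereocentre.

Step 24
Reactants: 34 hepta-O-benzyl ether
Product: 35 (2R,3R,4R)-2-(4-hydroxyphenyl)-6-[(2R,3R,4S)-2-(3,4-dihydroxyphenyl)-3,7,8-trihydroxychroman-4-yl]chromane-3,4,7,8-tetrol
Conditions: H2 (1 atm), Pd(OH)2/C, THF/MeOH, rt; filtration under argon
Reagents that add atoms: none
Why: Hydrogenolysis of the seven aryl benzyl ethers under neutral conditions; the reaction is stopped at full debenzylation so that the benzylic C2–O1 bonds and the C4 hydroxyl of unit T are not reduced.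

## Compound list

1 | 2,3,4-trihydroxybenzaldehyde | O=Cc1ccc(O)c(O)c1O | starting material
2 | 4-formyl-2,3-dihydroxyphenyl 4-methylbenzenesulfonate | O=Cc1ccc(OS(=O)(=O)c2ccc(C)cc2)c(O)c1O | intermediate
3 | 4-formyl-2,3-dimethoxyphenyl 4-methylbenzenesulfonate | O=Cc1ccc(OS(=O)(=O)c2ccc(C)cc2)c(OC)c1OC | intermediate
4 | 1-(2,3-dimethoxyphenyl)ethan-1-one | CC(=O)c1cccc(OC)c1OC | starting material
5 | (E)-4-[3-(2,3-dimethoxyphenyl)-3-oxoprop-1-en-1-yl]-2,3-dimethoxyphenyl 4-methylbenzenesulfonate | COc1cccc(C(=O)/C=C/c2ccc(OS(=O)(=O)c3ccc(C)cc3)c(OC)c2OC)c1OC | intermediate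
6 | racemic 3-[2,3-dimethoxy-4-(tosyloxy)phenyl]-6,7-dimethoxyindan-1-one | COc1ccc2C(CC(=O)c2c1OC)c1ccc(OS(=O)(=O)c3ccc(C)cc3)c(OC)c1OC | intermediate
7 | racemic 3-[2,3-dihydroxy-4-(tosyloxy)phenyl]-6,7-dihydroxyindan-1-one | Oc1ccc2C(CC(=O)c2c1O)c1ccc(OS(=O)(=O)c3ccc(C)cc3)c(O)c1O | intermediate
8 | racemic 3-[2,3-bis(benzyloxy)-4-(tosyloxy)phenyl]-6,7-bis(benzyloxy)indan-1-one | Cc1ccc(cc1)S(=O)(=O)Oc1ccc(C4CC(=O)c5c4ccc(OCc6ccccc6)c5OCc5ccccc5)c(OCc2ccccc2)c1OCc1ccccc1 | intermediate
9 | racemic 1-[2,3-bis(benzyloxy)-4-(tosyloxy)phenyl]-4,5-bis(benzyloxy)-3-(trimethylsilyloxy)-1H-indene | Cc1ccc(cc1)S(=O)(=O)Oc1ccc(C4C=C(O[Si](C)(C)C)c5c4ccc(OCc6ccccc6)c5OCc5ccccc5)c(OCc2ccccc2)c1OCc1ccccc1 | intermediate (not isolated)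
10 | 3-[2,3-bis(benzyloxy)-4-(tosyloxy)phenyl]-6,7-bis(benzyloxy)-1H-inden-1-one | Cc1ccc(cc1)S(=O)(=O)Oc1ccc(C4=CC(=O)c5c4ccc(OCc6ccccc6)c5OCc5ccccc5)c(OCc2ccccc2)c1OCc1ccccc1 | intermediate
11 | (3R)-3-[2,3-bis(benzyloxy)-4-(tosyloxy)phenyl]-6,7-bis(benzyloxy)indan-1-one | Cc1ccc(cc1)S(=O)(=O)Oc1ccc([C@@H]4CC(=O)c5c4ccc(OCc6ccccc6)c5OCc5ccccc5)c(OCc2ccccc2)c1OCc1ccccc1 | intermediate
12 | Criegee adduct, (3R)-3-aryl-6,7-bis(benzyloxy)-1-hydroxyindan-1-yl 3-chloroperoxybenzoate (C1 unassigned) | Cc1ccc(cc1)S(=O)(=O)Oc1ccc([C@@H]4CC(O)(OOC(=O)c7cccc(Cl)c7)c5c4ccc(OCc6ccccc6)c5OCc5ccccc5)c(OCc2ccccc2)c1OCc1ccccc1 | intermediate (not isolated)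
13 | (4S)-4-[2,3-bis(benzyloxy)-4-(tosyloxy)phenyl]-7,8-bis(benzyloxy)-3,4-dihydrocoumarin | Cc1ccc(cc1)S(=O)(=O)Oc1ccc([C@@H]4CC(=O)Oc5c4ccc(OCc6ccccc6)c5OCc5ccccc5)c(OCc2ccccc2)c1OCc1ccccc1 | intermediate
14 | (3R,4S)-4-[2,3-bis(benzyloxy)-4-(tosyloxy)phenyl]-7,8-bis(benzyloxy)-3-hydroxy-3,4-dihydrocoumarin (3,4-trans) | Cc1ccc(cc1)S(=O)(=O)Oc1ccc([C@@H]4[C@@H](O)C(=O)Oc5c4ccc(OCc6ccccc6)c5OCc5ccccc5)c(OCc2ccccc2)c1OCc1ccccc1 | intermediate
15 | (3R,4S)-4-[2,3-bis(benzyloxy)-4-(tosyloxy)phenyl]-7,8-bis(benzyloxy)-2-oxochroman-3-yl pivalate | Cc1ccc(cc1)S(=O)(=O)Oc1ccc([C@@H]4[C@@H](OC(=O)C(C)(C)C)C(=O)Oc5c4ccc(OCc6ccccc6)c5OCc5ccccc5)c(OCc2ccccc2)c1OCc1ccccc1 | intermediate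
16 | (2R,3R)-3-[3,4-bis(benzyloxy)-2-hydroxyphenyl]-3-[2,3-bis(benzyloxy)-4-(tosyloxy)phenyl]-1-[methoxy(methyl)amino]-1-oxopropan-2-yl pivalate | Cc1ccc(cc1)S(=O)(=O)Oc1ccc([C@@H](c5ccc(OCc6ccccc6)c(OCc6ccccc6)c5O)[C@@H](OC(=O)C(C)(C)C)C(=O)N(C)OC)c(OCc2ccccc2)c1OCc1ccccc1 | intermediate
17 | 4-bromo-1,2-bis(benzyloxy)benzene | Brc1ccc(OCc2ccccc2)c(OCc2ccccc2)c1 | starting material
18 | [3,4-bis(benzyloxy)phenyl]magnesium bromide | Br[Mg]c1ccc(OCc2ccccc2)c(OCc2ccccc2)c1 | intermediate (not isolated)
19 | (2R,3R)-1-[3,4-bis(benzyloxy)phenyl]-3-[3,4-bis(benzyloxy)-2-hydroxyphenyl]-3-[2,3-bis(benzyloxy)-4-(tosyloxy)phenyl]-1-oxopropan-2-yl pivalate | Cc1ccc(cc1)S(=O)(=O)Oc1ccc([C@@H](c5ccc(OCc6ccccc6)c(OCc6ccccc6)c5O)[C@@H](OC(=O)C(C)(C)C)C(=O)c5ccc(OCc6ccccc6)c(OCc6ccccc6)c5)c(OCc2ccccc2)c1OCc1ccccc1 | intermediate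
20 | cyclic hemiketal of 19, (3R,4S)-2-hydroxychroman-3-yl pivalate (C2 unassigned) | Cc1ccc(cc1)S(=O)(=O)Oc1ccc([C@H]4c5ccc(OCc6ccccc6)c(OCc6ccccc6)c5OC(O)(c5ccc(OCc6ccccc6)c(OCc6ccccc6)c5)[C@@H]4OC(=O)C(C)(C)C)c(OCc2ccccc2)c1OCc1ccccc1 | intermediate (not isolated)
21 | (2R,3R,4S)-7,8-bis(benzyloxy)-2-[3,4-bis(benzyloxy)phenyl]-4-[2,3-bis(benzyloxy)-4-(tosyloxy)phenyl]chroman-3-yl pivalate (2,3-cis, 3,4-trans) | Cc1ccc(cc1)S(=O)(=O)Oc1ccc([C@H]4c5ccc(OCc6ccccc6)c(OCc6ccccc6)c5O[C@H](c5ccc(OCc6ccccc6)c(OCc6ccccc6)c5)[C@@H]4OC(=O)C(C)(C)C)c(OCc2ccccc2)c1OCc1ccccc1 | intermediate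
22 | (2R,3R,4S)-7,8-bis(benzyloxy)-2-[3,4-bis(benzyloxy)phenyl]-4-[2,3-bis(benzyloxy)-4-hydroxyphenyl]chroman-3-yl pivalate | Oc1ccc([C@H]4c5ccc(OCc6ccccc6)c(OCc6ccccc6)c5O[C@H](c5ccc(OCc6ccccc6)c(OCc6ccccc6)c5)[C@@H]4OC(=O)C(C)(C)C)c(OCc2ccccc2)c1OCc1ccccc1 | intermediate
23 | (2R,3R,4R)-7,8-bis(benzyloxy)-2-[3,4-bis(benzyloxy)phenyl]-4-[2,3-bis(benzyloxy)-5-formyl-4-hydroxyphenyl]chroman-3-yl pivalate | Oc1c(C=O)cc([C@H]4c5ccc(OCc6ccccc6)c(OCc6ccccc6)c5O[C@H](c5ccc(OCc6ccccc6)c(OCc6ccccc6)c5)[C@@H]4OC(=O)C(C)(C)C)c(OCc2ccccc2)c1OCc1ccccc1 | intermediate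
24 | (2R,3R,4R)-7,8-bis(benzyloxy)-2-[3,4-bis(benzyloxy)phenyl]-4-[2,3-bis(benzyloxy)-4-hydroxy-5-(1-hydroxyprop-2-yn-1-yl)phenyl]chroman-3-yl pivalate (carbinol epimers) | Oc1c(C(O)C#C)cc([C@H]4c5ccc(OCc6ccccc6)c(OCc6ccccc6)c5O[C@H](c5ccc(OCc6ccccc6)c(OCc6ccccc6)c5)[C@@H]4OC(=O)C(C)(C)C)c(OCc2ccccc2)c1OCc1ccccc1 | intermediate
25 | (2R,3R,4R)-7,8-bis(benzyloxy)-2-[3,4-bis(benzyloxy)phenyl]-4-[2,3-bis(benzyloxy)-4-hydroxy-5-(prop-2-ynoyl)phenyl]chroman-3-yl pivalate | Oc1c(C(=O)C#C)cc([C@H]4c5ccc(OCc6ccccc6)c(OCc6ccccc6)c5O[C@H](c5ccc(OCc6ccccc6)c(OCc6ccccc6)c5)[C@@H]4OC(=O)C(C)(C)C)c(OCc2ccccc2)c1OCc1ccccc1 | intermediate (not isolated)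
26 | (2R,3R,4R)-7,8-bis(benzyloxy)-2-[3,4-bis(benzyloxy)phenyl]-4-{2,3-bis(benzyloxy)-5-[(E)-3-(diethylamino)prop-2-enoyl]-4-hydroxyphenyl}chroman-3-yl pivalate | Oc1c(C(=O)/C=C/N(CC)CC)cc([C@H]4c5ccc(OCc6ccccc6)c(OCc6ccccc6)c5O[C@H](c5ccc(OCc6ccccc6)c(OCc6ccccc6)c5)[C@@H]4OC(=O)C(C)(C)C)c(OCc2ccccc2)c1OCc1ccccc1 | intermediate (not isolated)
27 | (2R,3R,4R)-7,8-bis(benzyloxy)-4-[7,8-bis(benzyloxy)-4-oxo-4H-chromen-6-yl]-2-[3,4-bis(benzyloxy)phenyl]chroman-3-yl pivalate | O=c1ccoc2c(OCc6ccccc6)c(OCc6ccccc6)c([C@H]4c5ccc(OCc6ccccc6)c(OCc6ccccc6)c5O[C@H](c5ccc(OCc6ccccc6)c(OCc6ccccc6)c5)[C@@H]4OC(=O)C(C)(C)C)cc12 | intermediate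
28 | 4-(benzyloxy)phenylboronic acid | OB(O)c1ccc(OCc2ccccc2)cc1 | starting material
29 | (2R,3R,4R)-7,8-bis(benzyloxy)-4-{(2S)-7,8-bis(benzyloxy)-2-[4-(benzyloxy)phenyl]-4-oxochroman-6-yl}-2-[3,4-bis(benzyloxy)phenyl]chroman-3-yl pivalate | O(Cc7ccccc7)c1ccc([C@H]2Oc3c(cc([C@H]4c5ccc(OCc6ccccc6)c(OCc6ccccc6)c5O[C@H](c5ccc(OCc6ccccc6)c(OCc6ccccc6)c5)[C@@H]4OC(=O)C(C)(C)C)c(OCc6ccccc6)c3OCc3ccccc3)C(=O)C2)cc1 | intermediate
30 | trimethylsilyl enol ether of 29, (2S)-4-(trimethylsilyloxy)-2H-chromene | O(Cc7ccccc7)c1ccc([C@H]2Oc3c(cc([C@H]4c5ccc(OCc6ccccc6)c(OCc6ccccc6)c5O[C@H](c5ccc(OCc6ccccc6)c(OCc6ccccc6)c5)[C@@H]4OC(=O)C(C)(C)C)c(OCc6ccccc6)c3OCc3ccccc3)C(O[Si](C)(C)C)=C2)cc1 | intermediate (not isolated)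
31 | (2R,3R,4R)-7,8-bis(benzyloxy)-4-{(2R,3R)-7,8-bis(benzyloxy)-2-[4-(benzyloxy)phenyl]-3-bromo-4-oxochroman-6-yl}-2-[3,4-bis(benzyloxy)phenyl]chroman-3-yl pivalate (2,3-trans in unit T) | O(Cc7ccccc7)c1ccc([C@H]2Oc3c(cc([C@H]4c5ccc(OCc6ccccc6)c(OCc6ccccc6)c5O[C@H](c5ccc(OCc6ccccc6)c(OCc6ccccc6)c5)[C@@H]4OC(=O)C(C)(C)C)c(OCc6ccccc6)c3OCc3ccccc3)C(=O)[C@@H]2Br)cc1 | intermediate
32 | (2R,3R,4R)-7,8-bis(benzyloxy)-4-{(2R,3S,4R)-7,8-bis(benzyloxy)-2-[4-(benzyloxy)phenyl]-3-bromo-4-hydroxychroman-6-yl}-2-[3,4-bis(benzyloxy)phenyl]chroman-3-yl pivalate (Br trans to aryl and to OH) | O(Cc7ccccc7)c1ccc([C@H]2Oc3c(cc([C@H]4c5ccc(OCc6ccccc6)c(OCc6ccccc6)c5O[C@H](c5ccc(OCc6ccccc6)c(OCc6ccccc6)c5)[C@@H]4OC(=O)C(C)(C)C)c(OCc6ccccc6)c3OCc3ccccc3)[C@@H](O)[C@@H]2Br)cc1 | intermediate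
33 | cyclic 3,4-carbonate of unit T (all-cis; 2R,3S,4R in flavan numbering) with unit M as its (2R,3R,4R) 3-pivalate, all phenols benzylated | O(Cc7ccccc7)c1ccc([C@H]2Oc3c(cc([C@H]4c5ccc(OCc6ccccc6)c(OCc6ccccc6)c5O[C@H](c5ccc(OCc6ccccc6)c(OCc6ccccc6)c5)[C@@H]4OC(=O)C(C)(C)C)c(OCc6ccccc6)c3OCc3ccccc3)[C@H]7OC(=O)O[C@@H]27)cc1 | intermediate
34 | (2R,3R,4R)-7,8-bis(benzyloxy)-2-[4-(benzyloxy)phenyl]-6-{(2R,3R,4R)-7,8-bis(benzyloxy)-2-[3,4-bis(benzyloxy)phenyl]-3-hydroxychroman-4-yl}chromane-3,4-diol | O(Cc7ccccc7)c1ccc([C@H]2Oc3c(cc([C@H]4c5ccc(OCc6ccccc6)c(OCc6ccccc6)c5O[C@H](c5ccc(OCc6ccccc6)c(OCc6ccccc6)c5)[C@@H]4O)c(OCc6ccccc6)c3OCc3ccccc3)[C@@H](O)[C@H]2O)cc1 | intermediate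
35 | (2R,3R,4R)-2-(4-hydroxyphenyl)-6-[(2R,3R,4S)-2-(3,4-dihydroxyphenyl)-3,7,8-trihydroxychroman-4-yl]chromane-3,4,7,8-tetrol | Oc1ccc([C@H]2Oc3c(cc([C@H]4c5ccc(O)c(O)c5O[C@H](c5ccc(O)c(O)c5)[C@@H]4O)c(O)c3O)[C@@H](O)[C@H]2O)cc1 | target

## Step count and least certain steps

Total step count: 24. Longest linear sequence: 24 steps, from 1 to 35; compounds 4, 17 and 28 are bought and enter at steps 3, 13 and 19.

**Step 9 (key step).** The methylene carbon may migrate instead of the aryl carbon, or addition of the peracid to the hindered, conjugated carbonyl may be so slow that oxidation of the benzyloxy‑substituted rings takes over. Fallback from 11: chelation‑controlled cleavage of the benzyl ether peri to the carbonyl (BCl3, CH2Cl2, −78 °C) gives the 7‑hydroxyindanone F1. Dakin oxidation of this ortho‑hydroxyaryl ketone (H2O2, NaOH, then acidification) can only shift the aryl carbon and, after relactonisation, gives the 8‑hydroxy lactone F2. Benzylation (BnBr, K2CO3, acetone) returns to 13.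

**Step 14.** Facial selectivity of hydride delivery may be poor: attack through the diequatorial conformer of the cation, anti to the C4 aryl, would give the 2,3‑trans ring. The new benzylic ether may also ionise and be reduced further. Fallback from 19: oxazaborolidine‑catalysed borane reduction, with the catalyst antipode chosen to give the (1S) carbinol F3, sets C2 in the open chain. An intramolecular Mitsunobu etherification (PPh3, DIAD, THF) then closes O1–C2 with inversion and returns to 21.

**Step 8.** Enantioselection may be incomplete with the ortho‑substituted β‑aryl group, or 1,2‑reduction of the product may set in. Fallback from 8: transfer‑hydrogenative kinetic resolution of the racemic indanone (RuCl(p‑cymene)[TsDPEN] of the antipode that consumes the 3S ketone, HCO2H/Et3N). The 3S enantiomer is reduced to the cis‑indanol F4, and the unreacted ketone is recovered as 11.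

**Step 19.** Insertion into the electron‑rich, crowded chromone may be slow, so that protodeboronation consumes 28, or the flavanone may open and reclose with loss of configuration at C2. Fallback from 27: rhodium‑catalysed asymmetric 1,4‑addition of the arylzinc chloride F5 in the presence of TMSCl ([RhCl((S)‑BINAP)]2, THF, rt) traps the adduct directly as silyl enol ether 30, at which point the route is rejoined.

**Step 22.** Closure of the carbonate may stall because the displacement needs the all‑axial conformer. Fallback from 32: acetylation of the C4 hydroxyl (Ac2O, pyridine) gives F6. Silver‑assisted departure of bromide with participation of the acetate (AgOAc, wet AcOH, Woodward‑type cis‑hydroxylation) gives the cis hydroxy acetate F7 through the acetoxonium ion, and the conditions of step 23 then lead to 34.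

Further compounds
F1 | step 9 | (3R)-6-(benzyloxy)-3-[2,3-bis(benzyloxy)-4-(tosyloxy)phenyl]-7-hydroxyindan-1-one | Cc1ccc(cc1)S(=O)(=O)Oc1ccc([C@@H]4CC(=O)c5c4ccc(OCc6ccccc6)c5O)c(OCc2ccccc2)c1OCc1ccccc1
F2 | step 9 | (4S)-7-(benzyloxy)-4-[2,3-bis(benzyloxy)-4-(tosyloxy)phenyl]-8-hydroxy-3,4-dihydrocoumarin | Cc1ccc(cc1)S(=O)(=O)Oc1ccc([C@@H]4CC(=O)Oc5c4ccc(OCc6ccccc6)c5O)c(OCc2ccccc2)c1OCc1ccccc1
F3 | step 14 | (1S,2R,3R)-1-[3,4-bis(benzyloxy)phenyl]-3-[3,4-bis(benzyloxy)-2-hydroxyphenyl]-3-[2,3-bis(benzyloxy)-4-(tosyloxy)phenyl]-1-hydroxypropan-2-yl pivalate | Cc1ccc(cc1)S(=O)(=O)Oc1ccc([C@@H](c5ccc(OCc6ccccc6)c(OCc6ccccc6)c5O)[C@@H](OC(=O)C(C)(C)C)[C@@H](O)c5ccc(OCc6ccccc6)c(OCc6ccccc6)c5)c(OCc2ccccc2)c1OCc1ccccc1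
F4 | step 8 | (1R,3S)-3-[2,3-bis(benzyloxy)-4-(tosyloxy)phenyl]-6,7-bis(benzyloxy)indan-1-ol (cis) | Cc1ccc(cc1)S(=O)(=O)Oc1ccc([C@H]4C[C@@H](O)c5c4ccc(OCc6ccccc6)c5OCc5ccccc5)c(OCc2ccccc2)c1OCc1ccccc1
F5 | step 19 | [4-(benzyloxy)phenyl]zinc chloride | Cl[Zn]c1ccc(OCc2ccccc2)cc1
F6 | step 22 | 4-O-acetate of bromohydrin 32 | O(Cc7ccccc7)c1ccc([C@H]2Oc3c(cc([C@H]4c5ccc(OCc6ccccc6)c(OCc6ccccc6)c5O[C@H](c5ccc(OCc6ccccc6)c(OCc6ccccc6)c5)[C@@H]4OC(=O)C(C)(C)C)c(OCc6ccccc6)c3OCc3ccccc3)[C@@H](OC(C)=O)[C@@H]2Br)cc1
F7 | step 22 | all-cis 3-O-acetyl-4-hydroxy derivative of unit T with unit M as its 3-pivalate | O(Cc7ccccc7)c1ccc([C@H]2Oc3c(cc([C@H]4c5ccc(OCc6ccccc6)c(OCc6ccccc6)c5O[C@H](c5ccc(OCc6ccccc6)c(OCc6ccccc6)c5)[C@@H]4OC(=O)C(C)(C)C)c(OCc6ccccc6)c3OCc3ccccc3)[C@@H](O)[C@H]2OC(C)=O)cc1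
A1 | alternative 1 | 4-{1-[3,4-bis(benzyloxy)-2-hydroxyphenyl]-3-[3,4-bis(benzyloxy)phenyl]prop-2-yn-1-yl}-2,3-bis(benzyloxy)phenol, C1 configured as C4 of unit M | Oc1ccc([C@H](C#Cc2ccc(OCc3ccccc3)c(OCc3ccccc3)c2)c2ccc(OCc3ccccc3)c(OCc3ccccc3)c2O)c(OCc2ccccc2)c1OCc1ccccc1
A2 | alternative 2 | nona-O-benzyl ether of the target carrying the C4 hydroxyl of unit T as its tert-butyldimethylsilyl ether | O(Cc7ccccc7)c1ccc([C@H]2Oc3c(cc([C@H]4c5ccc(OCc6ccccc6)c(OCc6ccccc6)c5O[C@H](c5ccc(OCc6ccccc6)c(OCc6ccccc6)c5)[C@@H]4OCc4ccccc4)c(OCc4ccccc4)c3OCc3ccccc3)[C@@H](O[Si](C)(C)C(C)(C)C)[C@H]2OCc2ccccc2)cc1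
A3 | alternative 3 | octa-O-benzyl ether of the target with the 3,4-diol of unit T free | O(Cc7ccccc7)c1ccc([C@H]2Oc3c(cc([C@H]4c5ccc(OCc6ccccc6)c(OCc6ccccc6)c5O[C@H](c5ccc(OCc6ccccc6)c(OCc6ccccc6)c5)[C@@H]4OCc4ccccc4)c(OCc4ccccc4)c3OCc3ccccc3)[C@@H](O)[C@H]2O)cc1
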